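**Retrosynthetic overview**

- Gentiside K is tetracosyl 2,3-dihydroxybenzoate. Its benzene ring carries the ester on C1 and hydroxyls on C2 and C3 in a row, and the edge C4–C5–C6 is unsubstituted; the strategy rests on this.
- The arene is taken back (desilylation, then dehydrogenation with tautomerisation) to a 3-silyloxy-2-oxocyclohex-4-ene-1-carboxylate. Its only ring is opened at C4=C5 by ring-closing metathesis of a vinyl group on C3 and an allyl group on C1.
- The diene is an acyclic α-allyl β-keto ester in which the C1/C2/C3 oxygen pattern is already fixed. It comes from C-allylation of tetracosyl 4-silyloxy-3-oxohex-5-enoate, which is assembled from O-silylated 2-hydroxybut-3-enoic acid, Meldrum's acid and tetracosan-1-ol.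
- One ring is formed (step 4) and aromatised (step 5); the phenol is unmasked last.

Key step: step 4

Assumption: all chiral intermediates are used as racemates or diastereomer mixtures, since the target is achiral and both ring stereocentres vanish on aromatisation.

**Route**

Step 1
Reactants: 1 2-hydroxybut-3-enoic acid (racemic)
Product: 3 2-(tert-butyldimethylsilyloxy)but-3-enoic acid (racemic), via bis-silyl derivative 2 (not isolated)
Conditions: TBSCl (2.4 equiv), imidazole, DMF, 0 °C to rt; then K2CO3, THF/MeOH/H2O, rt; aq. citric acid work-up (pH 4)
Reagents that add atoms: tert-butyldimethylsilyl chloride (TBSCl), CC(C)(C)[Si](C)(C)Cl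
Why: Exhaustive O-silylation of hydroxyl and carboxyl followed by selective carbonate solvolysis of the labile silyl ester is the standard route to an α-silyloxy acid, and no base strong enough to move the β,γ-alkene into conjugation is present.

Step 2
Reactants: 3 2-(tert-butyldimethylsilyloxy)but-3-enoic acid (racemic); 4 Meldrum's acid (2,2-dimethyl-1,3-dioxane-4,6-dione); 5 tetracosan-1-ol
Product: 7 tetracosyl 4-(tert-butyldimethylsilyloxy)-3-oxohex-5-enoate (racemic), via acyl Meldrum's acid 6 (not isolated)
Conditions: 3, 4, DCC, DMAP, CH2Cl2, 0 °C to rt; filter, cold aq. KHSO4 wash, concentrate; then 5, toluene, 90 °C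
Reagents that add atoms: none
Why: Carbodiimide/DMAP C-acylation of Meldrum's acid followed by thermal alcoholysis (Oikawa–Yonemitsu β-keto ester synthesis) should lose acetone and CO2 and install the tetracosyl ester under neutral conditions, at a temperature where the waxy alcohol is in solution.

Step 3
Reactants: 7 tetracosyl 4-(tert-butyldimethylsilyloxy)-3-oxohex-5-enoate (racemic); 8 allyl bromide
Product: 9 tetracosyl 2-allyl-4-(tert-butyldimethylsilyloxy)-3-oxohex-5-enoate (diastereomer mixture)
Conditions: 8 (1.05 equiv), K2CO3, acetone, 50 °C
Reagents that add atoms: none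
Why: C-alkylation of a β-keto ester enolate (acetoacetic ester alkylation) with a reactive allylic halide should occur only at the doubly activated C2–H, since the weak base leaves the C4–H untouched; the new C2 stereocentre is formed without control, which does not matter because it is destroyed in step 5.

Step 4
Reactants: 9 tetracosyl 2-allyl-4-(tert-butyldimethylsilyloxy)-3-oxohex-5-enoate (diastereomer mixture)
Product: 10 tetracosyl 3-(tert-butyldimethylsilyloxy)-2-oxocyclohex-4-ene-1-carboxylate (diastereomer mixture)
Conditions: second-generation Grubbs catalyst (H2IMes)(PCy3)Cl2Ru=CHPh (5 mol %), degassed CH2Cl2 (0.005 M), 40 °C, argon sweep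
Reagents that add atoms: none
Why: The ruthenium benzylidene should exchange onto the unhindered allyl terminus of 9, the new alkylidene should add across the tethered vinyl group to give a ruthenacyclobutane, and cycloreversion should release the ring alkene and a ruthenium methylidene that carries the cycle on with loss of ethylene (ring-closing olefin metathesis). The closest known reaction type is the closure of 1,7-dienes with a carbonyl group in the tether to cyclohexenones that serve as phenol precursors. The one ring formed is the six-membered carbocycle, closed by joining the two internal alkene carbons as the C4=C5 bond (ring numbering: C1 ester, C2 ketone, C3 silyloxy), with C6 supplied by the allyl CH2. No stereocentre is created; the two existing ones (C1 and C3) are carried as a mixture, both diastereomers can reach the ring, and both are erased in step 5. The step needs cyclisation to win over acyclic diene metathesis and alkene migration: high dilution, two monosubstituted alkenes and an unstrained six-membered product favour closure, the bulky allylic silyl ether steers initiation to the allyl arm, and the neutral 40 °C conditions should leave the C3–O bond in place.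

Step 5
Reactants: 10 tetracosyl 3-(tert-butyldimethylsilyloxy)-2-oxocyclohex-4-ene-1-carboxylate (diastereomer mixture)
Product: 11 tetracosyl 3-(tert-butyldimethylsilyloxy)-2-hydroxybenzoate
Conditions: DDQ (1.1 equiv), toluene, rt
Reagents that add atoms: none
Why: The enol tautomer of the cyclic β-keto ester is a cyclohexa-1,4-diene with a doubly allylic C6–H2, so DDQ dehydrogenation (hydride abstraction from C6 or C3, then proton loss and keto–enol tautomerisation) should give the arene whichever hydrogen leaves first, erasing both stereocentres and keeping the silyl ether.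

Step 6
Reactants: 11 tetracosyl 3-(tert-butyldimethylsilyloxy)-2-hydroxybenzoate
Product: 12 tetracosyl 2,3-dihydroxybenzoate (Gentiside K)
Conditions: TBAF, AcOH, THF, 0 °C, argon
Reagents that add atoms: none
Why: Fluoride-mediated cleavage of an aryl silyl ether is fast at 0 °C, and the acetic acid buffer should keep the catechol protonated so that neither air oxidation nor attack on the ester takes place.

**Compound list**

1 | 2-hydroxybut-3-enoic acid (racemic) | C=CC(O)C(=O)O | starting material
2 | tert-butyldimethylsilyl 2-(tert-butyldimethylsilyloxy)but-3-enoate (racemic) | C=CC(O[Si](C)(C)C(C)(C)C)C(=O)O[Si](C)(C)C(C)(C)C | intermediate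
3 | 2-(tert-butyldimethylsilyloxy)but-3-enoic acid (racemic) | C=CC(O[Si](C)(C)C(C)(C)C)C(=O)O | intermediate
4 | Meldrum's acid (2,2-dimethyl-1,3-dioxane-4,6-dione) | CC1(C)OC(=O)CC(=O)O1 | starting material
5 | tetracosan-1-ol | CCCCCCCCCCCCCCCCCCCCCCCCO | starting material
6 | 5-[2-(tert-butyldimethylsilyloxy)-1-hydroxybut-3-en-1-ylidene]-2,2-dimethyl-1,3-dioxane-4,6-dione (acyl Meldrum's acid, enol form, racemic) | CC1(C)OC(=O)C(=C(O)C(O[Si](C)(C)C(C)(C)C)C=C)C(=O)O1 | intermediate
7 | tetracosyl 4-(tert-butyldimethylsilyloxy)-3-oxohex-5-enoate (racemic) | CCCCCCCCCCCCCCCCCCCCCCCCOC(=O)CC(=O)C(O[Si](C)(C)C(C)(C)C)C=C | intermediate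
8 | allyl bromide | C=CCBr | starting material
9 | tetracosyl 2-allyl-4-(tert-butyldimethylsilyloxy)-3-oxohex-5-enoate (diastereomer mixture) | CCCCCCCCCCCCCCCCCCCCCCCCOC(=O)C(CC=C)C(=O)C(O[Si](C)(C)C(C)(C)C)C=C | intermediate
10 | tetracosyl 3-(tert-butyldimethylsilyloxy)-2-oxocyclohex-4-ene-1-carboxylate (diastereomer mixture) | CCCCCCCCCCCCCCCCCCCCCCCCOC(=O)C1CC=CC(O[Si](C)(C)C(C)(C)C)C1=O | intermediate
11 | tetracosyl 3-(tert-butyldimethylsilyloxy)-2-hydroxybenzoate | CCCCCCCCCCCCCCCCCCCCCCCCOC(=O)c1cccc(O[Si](C)(C)C(C)(C)C)c1O | intermediate
12 | tetracosyl 2,3-dihydroxybenzoate (Gentiside K) | CCCCCCCCCCCCCCCCCCCCCCCCOC(=O)c1cccc(O)c1O | target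

**Step count**

Total steps: 6. Longest linear sequence: 6 steps (1 → 3 → 7 → 9 → 10 → 11 → 12).

**Steps most likely to fail**

1. Step 4 (ring-closing metathesis). The β-dicarbonyl unit may chelate the ruthenium alkylidene after initiation and stall turnover, ruthenium hydride species may migrate the alkenes, or silanol may be lost early so that the ring aromatises without its C3 oxygen. The fallback removes the β-dicarbonyl before ring closure. It sets out from 9: reduction of the ketone with NaBH4 in THF/MeOH at −20 °C should give tetracosyl 2-allyl-3-hydroxy-4-(tert-butyldimethylsilyloxy)hex-5-enoate F1. This hydroxy diene, which can neither chelate as an enolate nor aromatise, is closed with the same second-generation Grubbs catalyst (H2IMes)(PCy3)Cl2Ru=CHPh to tetracosyl 2-hydroxy-3-(tert-butyldimethylsilyloxy)cyclohex-4-ene-1-carboxylate F2. Oxidation of the carbinol with Dess–Martin periodinane (NaHCO3, CH2Cl2) brings the sequence back to the route at 10.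

2. Step 5 (dehydrogenation). Acid-promoted 1,4-elimination of silanol, driven by the hydroquinone by-product, may compete with hydride abstraction, or abstraction may be slow if the keto tautomer dominates. The fallback oxidises at the carbinol instead of at C–H. It sets out from 10: cleavage of the silyl ether with pyridine-buffered HF·pyridine in THF at 0 °C should give tetracosyl 3-hydroxy-2-oxocyclohex-4-ene-1-carboxylate F3. Oxidation with Dess–Martin periodinane (1.1 equiv, NaHCO3, CH2Cl2, 0 °C) should give tetracosyl 2,3-dioxocyclohex-4-ene-1-carboxylate F4, which is not isolated because double enolisation makes it the catechol. An aqueous Na2S2O4 wash would reduce any ortho-quinone formed by over-oxidation, and the sequence comes back to the route at 12.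

3. Step 3 (C-allylation). A second allylation of the product enolate, or O-allylation, may erode the yield of the mono-C-allyl compound. The fallback brings the allyl group in with the nucleophile. It sets out from 3: coupling with N,O-dimethylhydroxylamine hydrochloride (EDC, HOBt, iPr2NEt, CH2Cl2) should give N-methoxy-N-methyl-2-(tert-butyldimethylsilyloxy)but-3-enamide F5. In parallel, pent-4-enoic acid (C=CCCC(=O)O) and 5 are esterified (DCC, DMAP, CH2Cl2) to tetracosyl pent-4-enoate F6. The lithium enolate of F6 (LDA, THF, −78 to −40 °C, 2 equiv) is acylated by F5, and the stable tetrahedral chelate should release the β-keto ester only on acidic work-up. The sequence comes back to the route at 9 and bypasses 7.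

**Further compounds**

F1 | step 4 | tetracosyl 2-allyl-3-hydroxy-4-(tert-butyldimethylsilyloxy)hex-5-enoate (diastereomer mixture) | CCCCCCCCCCCCCCCCCCCCCCCCOC(=O)C(CC=C)C(O)C(O[Si](C)(C)C(C)(C)C)C=C
F2 | step 4 | tetracosyl 2-hydroxy-3-(tert-butyldimethylsilyloxy)cyclohex-4-ene-1-carboxylate (diastereomer mixture) | CCCCCCCCCCCCCCCCCCCCCCCCOC(=O)C1CC=CC(O[Si](C)(C)C(C)(C)C)C1O
F3 | step 5 | tetracosyl 3-hydroxy-2-oxocyclohex-4-ene-1-carboxylate (diastereomer mixture) | CCCCCCCCCCCCCCCCCCCCCCCCOC(=O)C1CC=CC(O)C1=O
F4 | step 5 | tetracosyl 2,3-dioxocyclohex-4-ene-1-carboxylate (racemic) | CCCCCCCCCCCCCCCCCCCCCCCCOC(=O)C1CC=CC(=O)C1=O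
F5 | step 3 | N-methoxy-N-methyl-2-(tert-butyldimethylsilyloxy)but-3-enamide (racemic) | CON(C)C(=O)C(O[Si](C)(C)C(C)(C)C)C=C
F6 | step 3 | tetracosyl pent-4-enoate | CCCCCCCCCCCCCCCCCCCCCCCCOC(=O)CCC=C
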